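**Retrosynthetic overview**
1. Ring A carries its carboxyl-bearing C7 between two unsubstituted CH carbons (C6 and C8), meta to the C5 oxygen. Nitrogen occupies exactly this place in a 4-alkoxy-5,6,7,8-tetrahydroisoquinoline, so ring A is carried as a pyridine and converted late, by exchanging N for a C–CO2tBu unit from tert-butyl acetate (bonds C7–C8 and C6–C7).
2. Order of rings: pyridine ring (bought as 3-(benzyloxy)-5-bromopyridine), then ring B, then the benzene ring A by the exchange on tetrahydroisoquinoline 33.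
3. Ring B is closed at C2–C3 by intramolecular alkylation of a sulfone-stabilised carbanion, followed by desulfonylation. The C4 arm comes from C4-lithiation and Evans methylation (sets C4); the C1 arm from a Pd coupling and an Ireland–Claisen rearrangement (sets C1 and C11).
4. The Claisen partner, allylic alcohol 23 (C11–C16), comes from (S)-3-bromo-2-methylpropan-1-ol (C15) and crotonaldehyde; its carbinol centre is set by CBS reduction.
5. End game: desilylation, acylation with 3-phenylpropanoyl chloride, acidolysis of the tert-butyl ester, hydrogenolysis of the benzyl ether.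

Key step: step 21

Remark: atoms are labelled on the tetralin frame of the target (ring A: C4a, C5–C8, C8a; ring B: C1–C4; side chain C11–C16, methyl groups on C11 and C15); in these labels the target SMILES reads 1S,4R,11S,15R, with the C1 and C4 substituents trans.

**Route**

Step 1
Reactants: 1 3-(benzyloxy)-5-bromopyridine
Product: 3 3-(benzyloxy)-5-bromo-4-methylpyridine, via aryllithium 2 (not isolated)
Conditions: LiN(iPr)2, THF, −78 °C; then MeI, −78 → −40 °C
Reagents that add atoms: iodomethane, CI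
Why: Directed ortho-lithiation at C4, the position flanked by bromine and the benzyloxy group, followed by SN2 methylation of the aryllithium at a temperature where halogen migration and pyridyne formation should not compete; this carbon becomes C4 of ring B.

Step 2
Reactants: 3 3-(benzyloxy)-5-bromo-4-methylpyridine
Product: 5 2-[3-(benzyloxy)-5-bromopyridin-4-yl]acetic acid, via picolyllithium 4 (not isolated)
Conditions: LiN(iPr)2, THF, −78 °C; CO2; aq. HCl to pH 4
Reagents that add atoms: carbon dioxide, O=C=O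
Why: Lateral (picolyl) lithiation of the 4-methyl group, the most acidic C–H of 3, and carboxylation of the benzylic anion give the arylacetic acid whose carboxyl carbon becomes C3.

Step 3
Reactants: 5 2-[3-(benzyloxy)-5-bromopyridin-4-yl]acetic acid; 6 (4S)-4-benzyl-1,3-oxazolidin-2-one
Product: 8 (4S)-4-benzyl-3-{2-[3-(benzyloxy)-5-bromopyridin-4-yl]acetyl}-1,3-oxazolidin-2-one, via mixed pivalic anhydride 7 (not isolated)
Conditions: tBuCOCl, Et3N, THF, −20 °C; then 6, LiCl, −20 °C → rt
Reagents that add atoms: (4S)-4-benzyl-1,3-oxazolidin-2-one 6, O=C1N[C@@H](Cc2ccccc2)CO1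
Why: Mixed-anhydride N-acylation of the Evans oxazolidinone (pivaloyl activation, LiCl/Et3N acyl transfer) attaches the auxiliary without a strong base.

Step 4
Reactants: 8 (4S)-4-benzyl-3-{2-[3-(benzyloxy)-5-bromopyridin-4-yl]acetyl}-1,3-oxazolidin-2-one
Product: 10 (4S)-4-benzyl-3-{(2S)-2-[3-(benzyloxy)-5-bromopyridin-4-yl]propanoyl}-1,3-oxazolidin-2-one, via sodium enolate 9 (not isolated)
Conditions: NaN(SiMe3)2, THF, −78 °C; MeI, −78 → −40 °C
Reagents that add atoms: iodomethane, CI
Why: Evans asymmetric alkylation, in which the chelated (Z)-sodium enolate is methylated on the face opposite the benzyl group of the (S)-auxiliary, should set the (S)-carbon that becomes C4 (4R in the target), while the flanking bromine and benzyloxy groups twist the pyridine out of conjugation and slow epimerisation of the product.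

Step 5
Reactants: 10 (4S)-4-benzyl-3-{(2S)-2-[3-(benzyloxy)-5-bromopyridin-4-yl]propanoyl}-1,3-oxazolidin-2-one
Product: 11 (2S)-2-[3-(benzyloxy)-5-bromopyridin-4-yl]propan-1-ol
Conditions: LiBH4, MeOH (1 equiv), THF, 0 °C
Reagents that add atoms: none
Why: Reductive cleavage of the N-acyl oxazolidinone gives the primary alcohol (C3) and returns the auxiliary, after which the benzylic centre is no longer α to a carbonyl group and should be configurationally safe.

Step 6
Reactants: 11 (2S)-2-[3-(benzyloxy)-5-bromopyridin-4-yl]propan-1-ol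
Product: 12 3-(benzyloxy)-5-bromo-4-[(2S)-1-(phenylsulfanyl)propan-2-yl]pyridine
Conditions: PhSSPh, nBu3P, THF, rt
Reagents that add atoms: diphenyl disulfide, c1ccc(cc1)SSc1ccccc1
Why: Hata thioetherification (phosphine–disulfide activation of the alcohol and SN2 displacement by thiophenolate) gives the phenyl sulfide under neutral conditions.

Step 7
Reactants: 12 3-(benzyloxy)-5-bromo-4-[(2S)-1-(phenylsulfanyl)propan-2-yl]pyridine
Product: 13 4-[(2S)-1-(benzenesulfonyl)propan-2-yl]-3-(benzyloxy)-5-bromopyridine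
Conditions: (NH4)6Mo7O24·4H2O (cat.), 30% H2O2, EtOH, 0 °C → rt
Reagents that add atoms: hydrogen peroxide, OO
Why: Molybdate-catalysed oxidation of sulfide to sulfone installs the carbanion-stabilising group at C3, and the electron-poor pyridine nitrogen should resist N-oxidation under these conditions.

Step 8
Reactants: 13 4-[(2S)-1-(benzenesulfonyl)propan-2-yl]-3-(benzyloxy)-5-bromopyridine; 14 (2-tert-butoxy-2-oxoethyl)zinc bromide
Product: 15 tert-butyl 2-{4-[(2S)-1-(benzenesulfonyl)propan-2-yl]-5-(benzyloxy)pyridin-3-yl}acetate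
Conditions: Pd2(dba)3 (cat.), XPhos (cat.), THF, 65 °C
Reagents that add atoms: (2-tert-butoxy-2-oxoethyl)zinc bromide 14, CC(C)(C)OC(=O)C[Zn]Br
Why: Negishi-type coupling of a Reformatsky reagent (palladium-catalysed α-arylation of a zinc ester enolate) replaces the hindered bromine by the CH2CO2tBu unit that supplies C1 and C2, under neutral conditions that leave the sulfone alone.

Step 9
Reactants: 15 tert-butyl 2-{4-[(2S)-1-(benzenesulfonyl)propan-2-yl]-5-(benzyloxy)pyridin-3-yl}acetate
Product: 16 2-{4-[(2S)-1-(benzenesulfonyl)propan-2-yl]-5-(benzyloxy)pyridin-3-yl}acetic acid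
Conditions: CF3CO2H, CH2Cl2, 0 °C → rt; adjust to pH 5
Reagents that add atoms: none
Why: Acidolysis of the tert-butyl ester (loss of isobutene through the tert-butyl cation) frees the arylacetic acid without touching the benzyl ether or the sulfone.

Step 10
Reactants: 17 (2S)-3-bromo-2-methylpropan-1-ol
Product: 18 [(2S)-3-bromo-2-methylpropoxy](tert-butyl)dimethylsilane
Conditions: tBuMe2SiCl, imidazole, CH2Cl2, 0 °C → rt
Reagents that add atoms: tert-butyldimethylsilyl chloride, CC(C)(C)[Si](C)(C)Cl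
Why: Standard silylation of the primary alcohol; the stereocentre, which becomes C15, comes from the chiral pool and is not touched.

Step 11
Reactants: 18 [(2S)-3-bromo-2-methylpropoxy](tert-butyl)dimethylsilane; 19 (E)-but-2-enal
Product: 21 (2R,5E)-1-[(tert-butyldimethylsilyl)oxy]-2-methylhept-5-en-4-ol as a mixture of both C4 epimers, via Grignard reagent 20 (not isolated)
Conditions: Mg, THF, 40 °C; then 19, −78 °C; aqueous work-up
Reagents that add atoms: (E)-but-2-enal 19, C/C=C/C=O
Why: Grignard formation and 1,2-addition to the enal join C13 to C14 and give the (E)-allylic alcohol without control at the carbinol carbon, which is corrected in steps 12 and 13.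

Step 12
Reactants: 21 (2R,5E)-1-[(tert-butyldimethylsilyl)oxy]-2-methylhept-5-en-4-ol (C4 epimers)
Product: 22 (2R,5E)-1-[(tert-butyldimethylsilyl)oxy]-2-methylhept-5-en-4-one
Conditions: MnO2, CH2Cl2, rt
Reagents that add atoms: none
Why: Allylic oxidation with MnO2 gives the (E)-enone without touching the silyl ether or the C2 stereocentre.

Step 13
Reactants: 22 (2R,5E)-1-[(tert-butyldimethylsilyl)oxy]-2-methylhept-5-en-4-one
Product: 23 (2R,4R,5E)-1-[(tert-butyldimethylsilyl)oxy]-2-methylhept-5-en-4-ol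
Conditions: (S)-2-methyl-CBS-oxazaborolidine (cat.), catecholborane, toluene, −78 °C
Reagents that add atoms: none
Why: Corey–Bakshi–Shibata reduction, in which the propenyl group acts as the large substituent toward the (S)-oxazaborolidine, should deliver hydride to give the (4R)-alcohol that the chair transition state of step 15 requires.

Step 14
Reactants: 16 2-{4-[(2S)-1-(benzenesulfonyl)propan-2-yl]-5-(benzyloxy)pyridin-3-yl}acetic acid; 23 (2R,4R,5E)-1-[(tert-butyldimethylsilyl)oxy]-2-methylhept-5-en-4-ol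
Product: 24 (2R,4R,5E)-1-[(tert-butyldimethylsilyl)oxy]-2-methylhept-5-en-4-yl 2-{4-[(2S)-1-(benzenesulfonyl)propan-2-yl]-5-(benzyloxy)pyridin-3-yl}acetate
Conditions: EDC·HCl, DMAP, CH2Cl2, 0 °C → rt
Reagents that add atoms: none
Why: Steglich esterification (carbodiimide activation, DMAP acyl transfer) joins the two fragments as the allylic arylacetate without touching any stereocentre.

Step 15
Reactants: 24 (2R,4R,5E)-1-[(tert-butyldimethylsilyl)oxy]-2-methylhept-5-en-4-yl 2-{4-[(2S)-1-(benzenesulfonyl)propan-2-yl]-5-(benzyloxy)pyridin-3-yl}acetate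
Product: 27 (2S,3S,4E,7R)-2-{4-[(2S)-1-(benzenesulfonyl)propan-2-yl]-5-(benzyloxy)pyridin-3-yl}-8-[(tert-butyldimethylsilyl)oxy]-3,7-dimethyloct-4-enoic acid, via silyl ketene acetal 25 (not isolated), via trimethylsilyl ester 26 (not isolated)
Conditions: LiN(SiMe3)2, THF, −78 °C; Me3SiCl, Et3N, −78 °C → rt → 45 °C; aq. NH4Cl
Reagents that add atoms: none
Why: Ireland–Claisen rearrangement, in which the arylacetate is expected to give the (Z)-silyl ketene acetal (aryl cis to OSiMe3) that rearranges through a chair transition state with the aryl group, the C11 methyl and the carbinol substituent all equatorial, should transfer the (4R)-carbinol configuration into C1 (S) and C11 (S) and form a new (E)-alkene.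

Step 16
Reactants: 27 (2S,3S,4E,7R)-2-{4-[(2S)-1-(benzenesulfonyl)propan-2-yl]-5-(benzyloxy)pyridin-3-yl}-8-[(tert-butyldimethylsilyl)oxy]-3,7-dimethyloct-4-enoic acid
Product: 28 (2S,3S,4E,7R)-2-{4-[(2S)-1-(benzenesulfonyl)propan-2-yl]-5-(benzyloxy)pyridin-3-yl}-8-[(tert-butyldimethylsilyl)oxy]-3,7-dimethyloct-4-en-1-ol
Conditions: LiAlH4, THF, 0 °C → rt
Reagents that add atoms: none
Why: Hydride reduction of the carboxylic acid to the primary alcohol (C2) should leave the sulfone, both ethers and the isolated alkene intact, and removes the carbonyl group that made C1 epimerisable.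

Step 17
Reactants: 28 (2S,3S,4E,7R)-2-{4-[(2S)-1-(benzenesulfonyl)propan-2-yl]-5-(benzyloxy)pyridin-3-yl}-8-[(tert-butyldimethylsilyl)oxy]-3,7-dimethyloct-4-en-1-ol
Product: 29 4-[(2S)-1-(benzenesulfonyl)propan-2-yl]-3-(benzyloxy)-5-[(2S,3S,4E,7R)-8-[(tert-butyldimethylsilyl)oxy]-1-iodo-3,7-dimethyloct-4-en-2-yl]pyridine
Conditions: I2, PPh3, imidazole, CH2Cl2, 0 °C → rt
Reagents that add atoms: iodine, II
Why: Appel-type iodination (alkoxyphosphonium formation and SN2 displacement by iodide) turns the primary alcohol into the electrophile for ring closure.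

Step 18
Reactants: 29 4-[(2S)-1-(benzenesulfonyl)propan-2-yl]-3-(benzyloxy)-5-[(2S,3S,4E,7R)-8-[(tert-butyldimethylsilyl)oxy]-1-iodo-3,7-dimethyloct-4-en-2-yl]pyridine
Product: 31 (5S,8S)-6-(benzenesulfonyl)-4-(benzyloxy)-8-[(2S,3E,6R)-7-[(tert-butyldimethylsilyl)oxy]-6-methylhept-3-en-2-yl]-5-methyl-5,6,7,8-tetrahydroisoquinoline as a mixture of C6 epimers, via sulfonyl carbanion 30 (not isolated)
Conditions: KN(SiMe3)2, THF (0.01 M), −78 → 0 °C
Reagents that add atoms: none
Why: Intramolecular alkylation of the α-sulfonyl carbanion (6-exo-tet SN2) forms the C2–C3 bond and closes ring B, with C1 and C4 (set independently in steps 15 and 4) ending up trans and the sulfonyl-bearing carbon formed as an epimer mixture that is erased in the next step.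

Step 19
Reactants: 31 (5S,8S)-6-(benzenesulfonyl)-4-(benzyloxy)-8-[(2S,3E,6R)-7-[(tert-butyldimethylsilyl)oxy]-6-methylhept-3-en-2-yl]-5-methyl-5,6,7,8-tetrahydroisoquinoline (C6 epimers)
Product: 32 (5R,8S)-4-(benzyloxy)-8-[(2S,3E,6R)-7-[(tert-butyldimethylsilyl)oxy]-6-methylhept-3-en-2-yl]-5-methyl-5,6,7,8-tetrahydroisoquinoline
Conditions: Na(Hg), Na2HPO4, MeOH/THF, −20 °C → rt
Reagents that add atoms: none
Why: Reductive desulfonylation with sodium amalgam (electron transfer, C–S cleavage, protonation) replaces the sulfonyl group by hydrogen, and the buffer keeps the medium from becoming basic enough to ionise the benzylic C4–H.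

Step 20
Reactants: 32 (5R,8S)-4-(benzyloxy)-8-[(2S,3E,6R)-7-[(tert-butyldimethylsilyl)oxy]-6-methylhept-3-en-2-yl]-5-methyl-5,6,7,8-tetrahydroisoquinoline
Product: 33 (5R,8S)-4-(benzyloxy)-8-[(2S,6R)-7-[(tert-butyldimethylsilyl)oxy]-6-methylheptan-2-yl]-5-methyl-5,6,7,8-tetrahydroisoquinoline
Conditions: TsNHNH2, NaOAc, DME/H2O, reflux
Reagents that add atoms: none
Why: Diimide reduction (concerted syn transfer of two hydrogens from HN=NH made in the flask) saturates the side-chain alkene and leaves the benzyl ether and the pyridine ring, which catalytic hydrogenation would endanger, untouched.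

Step 21
Reactants: 33 (5R,8S)-4-(benzyloxy)-8-[(2S,6R)-7-[(tert-butyldimethylsilyl)oxy]-6-methylheptan-2-yl]-5-methyl-5,6,7,8-tetrahydroisoquinoline; 34 tert-butyl acetate
Product: 41 tert-butyl (5R,8S)-4-(benzyloxy)-8-[(2S,6R)-7-[(tert-butyldimethylsilyl)oxy]-6-methylheptan-2-yl]-5-methyl-5,6,7,8-tetrahydronaphthalene-2-carboxylate, via lithium enolate 35 (not isolated), via N-triflylpyridinium triflate 36 (not isolated), via ring-opened azatriene 37 (not isolated), via triflamide adduct 38 (not isolated), via aminotrienoate 39 (not isolated), via aminocyclohexadiene 40 (not isolated)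
Conditions: (CF3SO2)2O, CH2Cl2, −78 °C; HNBn2, 2,4,6-collidine, −78 °C → rt; aqueous wash, solvent switch to THF; LiCH2CO2tBu (from 34 and LiN(iPr)2, THF, −78 °C), −78 °C → rt; then 70 °C; aq. NH4Cl
Reagents that add atoms: tert-butyl acetate 34, CC(=O)OC(C)(C)C
Why: Proposed new method: N-triflylation makes the two CH carbons next to nitrogen (the future C6 and C8) electrophilic, dibenzylamine adds to one of them and the 2-amino-1,2-dihydropyridine opens by 6π-electrocyclic ring opening to the N-triflyl azatriene 37; the lithium enolate of tert-butyl acetate then adds to the C=NTf terminus (38), triflamide is expelled with the push of the enamine nitrogen and loss of the α-proton gives amino-trienoate 39. Thermal disrotatory 6π-electrocyclisation of 39 closes the six-membered ring A by the second bond to the new carbon, and E1cB loss of dibenzylamine from 40 aromatises it, so the acetate carbon takes the place of nitrogen. The closest known reaction type is the Zincke ring opening of an N-activated pyridine followed by condensation with a carbon nucleophile, 6π-electrocyclisation and amine loss (as with ketone enolates and in the Ziegler–Hafner azulene synthesis), which has not been shown for an ester enolate or a pyridine with this substitution pattern. No stereocentre is created, because the two sp3 carbons of 40 become aromatic. No regiocontrol is needed, since whichever CH takes the amine the new carbon still ends between C6 and C8, and the cis geometry needed for closure is fixed by the C4a=C8a bond inside ring B. What must be preserved is C4, whose hydrogen is a lateral C–H of the N-triflylpyridinium; low temperature, the weak hindered base and the allylic strain against the benzyloxy group that planarisation would cost should keep it from ionising before the amine adds.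

Step 22
Reactants: 41 tert-butyl (5R,8S)-4-(benzyloxy)-8-[(2S,6R)-7-[(tert-butyldimethylsilyl)oxy]-6-methylheptan-2-yl]-5-methyl-5,6,7,8-tetrahydronaphthalene-2-carboxylate
Product: 42 tert-butyl (5R,8S)-4-(benzyloxy)-8-[(2S,6R)-7-hydroxy-6-methylheptan-2-yl]-5-methyl-5,6,7,8-tetrahydronaphthalene-2-carboxylate
Conditions: Bu4NF, THF, 0 °C → rt
Reagents that add atoms: none
Why: Fluoride-induced cleavage of the Si–O bond frees the primary alcohol while the tert-butyl ester and the benzyl ether stay inert.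

Step 23
Reactants: 42 tert-butyl (5R,8S)-4-(benzyloxy)-8-[(2S,6R)-7-hydroxy-6-methylheptan-2-yl]-5-methyl-5,6,7,8-tetrahydronaphthalene-2-carboxylate; 43 3-phenylpropanoyl chloride
Product: 44 tert-butyl (5R,8S)-4-(benzyloxy)-5-methyl-8-[(2S,6R)-6-methyl-7-[(3-phenylpropanoyl)oxy]heptan-2-yl]-5,6,7,8-tetrahydronaphthalene-2-carboxylate
Conditions: pyridine, DMAP (cat.), CH2Cl2, 0 °C → rt
Reagents that add atoms: 3-phenylpropanoyl chloride 43, O=C(Cl)CCc1ccccc1
Why: O-acylation of the primary alcohol by the acid chloride with DMAP as acyl-transfer catalyst installs the 3-phenylpropanoate.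

Step 24
Reactants: 44 tert-butyl (5R,8S)-4-(benzyloxy)-5-methyl-8-[(2S,6R)-6-methyl-7-[(3-phenylpropanoyl)oxy]heptan-2-yl]-5,6,7,8-tetrahydronaphthalene-2-carboxylate
Product: 45 (5R,8S)-4-(benzyloxy)-5-methyl-8-[(2S,6R)-6-methyl-7-[(3-phenylpropanoyl)oxy]heptan-2-yl]-5,6,7,8-tetrahydronaphthalene-2-carboxylic acid
Conditions: CF3CO2H, CH2Cl2, 0 °C → rt
Reagents that add atoms: none
Why: Acidolysis of the tert-butyl ester through the tert-butyl cation frees the C7 carboxylic acid under conditions where the primary alkyl ester and the aryl benzyl ether should persist.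

Step 25
Reactants: 45 (5R,8S)-4-(benzyloxy)-5-methyl-8-[(2S,6R)-6-methyl-7-[(3-phenylpropanoyl)oxy]heptan-2-yl]-5,6,7,8-tetrahydronaphthalene-2-carboxylic acid
Product: 46 (5R,8S)-4-hydroxy-5-methyl-8-[(2S,6R)-6-methyl-7-[(3-phenylpropanoyl)oxy]heptan-2-yl]-5,6,7,8-tetrahydronaphthalene-2-carboxylic acid
Conditions: H2 (1 atm), Pd/C, EtOAc, rt
Reagents that add atoms: none
Why: Hydrogenolysis of the aryl benzyl ether over Pd/C frees the C5 phenol and gives the target without affecting the esters, the acid or the stereocentres.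

**Compound list**
1 | 3-(benzyloxy)-5-bromopyridine | Brc1cncc(OCc2ccccc2)c1 | starting material
2 | 3-(benzyloxy)-5-bromo-4-lithiopyridine (formed in the flask) | [Li]c1c(Br)cncc1OCc1ccccc1 | intermediate
3 | 3-(benzyloxy)-5-bromo-4-methylpyridine | Cc1c(Br)cncc1OCc1ccccc1 | intermediate
4 | {[3-(benzyloxy)-5-bromopyridin-4-yl]methyl}lithium (formed in the flask) | [Li]Cc1c(Br)cncc1OCc1ccccc1 | intermediate
5 | 2-[3-(benzyloxy)-5-bromopyridin-4-yl]acetic acid | OC(=O)Cc1c(Br)cncc1OCc1ccccc1 | intermediate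
6 | (4S)-4-benzyl-1,3-oxazolidin-2-one | O=C1N[C@@H](Cc2ccccc2)CO1 | starting material
7 | 2-[3-(benzyloxy)-5-bromopyridin-4-yl]acetic pivalic anhydride (formed in the flask) | CC(C)(C)C(=O)OC(=O)Cc1c(Br)cncc1OCc1ccccc1 | intermediate
8 | (4S)-4-benzyl-3-{2-[3-(benzyloxy)-5-bromopyridin-4-yl]acetyl}-1,3-oxazolidin-2-one | O=C(Cc1c(Br)cncc1OCc1ccccc1)N1[C@@H](Cc2ccccc2)COC1=O | intermediate
9 | sodium (Z)-enolate of 8 (formed in the flask) | [Na+].[O-]/C(=C\c1c(Br)cncc1OCc1ccccc1)N1[C@@H](Cc2ccccc2)COC1=O | intermediate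
10 | (4S)-4-benzyl-3-{(2S)-2-[3-(benzyloxy)-5-bromopyridin-4-yl]propanoyl}-1,3-oxazolidin-2-one | O=C([C@@H](C)c1c(Br)cncc1OCc1ccccc1)N1[C@@H](Cc2ccccc2)COC1=O | intermediate
11 | (2S)-2-[3-(benzyloxy)-5-bromopyridin-4-yl]propan-1-ol | OC[C@@H](C)c1c(Br)cncc1OCc1ccccc1 | intermediate
12 | 3-(benzyloxy)-5-bromo-4-[(2S)-1-(phenylsulfanyl)propan-2-yl]pyridine | S(C[C@@H](C)c1c(Br)cncc1OCc1ccccc1)c1ccccc1 | intermediate
13 | 4-[(2S)-1-(benzenesulfonyl)propan-2-yl]-3-(benzyloxy)-5-bromopyridine | O=S(=O)(C[C@@H](C)c1c(Br)cncc1OCc1ccccc1)c1ccccc1 | intermediate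
14 | (2-tert-butoxy-2-oxoethyl)zinc bromide | CC(C)(C)OC(=O)C[Zn]Br | starting material
15 | tert-butyl 2-{4-[(2S)-1-(benzenesulfonyl)propan-2-yl]-5-(benzyloxy)pyridin-3-yl}acetate | CC(C)(C)OC(=O)Cc1cncc(OCc2ccccc2)c1[C@H](C)CS(=O)(=O)c1ccccc1 | intermediate
16 | 2-{4-[(2S)-1-(benzenesulfonyl)propan-2-yl]-5-(benzyloxy)pyridin-3-yl}acetic acid | OC(=O)Cc1cncc(OCc2ccccc2)c1[C@H](C)CS(=O)(=O)c1ccccc1 | intermediate
17 | (2S)-3-bromo-2-methylpropan-1-ol | BrC[C@@H](C)CO | starting material
18 | [(2S)-3-bromo-2-methylpropoxy](tert-butyl)dimethylsilane | BrC[C@@H](C)CO[Si](C)(C)C(C)(C)C | intermediate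
19 | (E)-but-2-enal (crotonaldehyde) | C/C=C/C=O | starting material
20 | {(2S)-3-[(tert-butyldimethylsilyl)oxy]-2-methylpropyl}magnesium bromide (formed in the flask) | Br[Mg]C[C@@H](C)CO[Si](C)(C)C(C)(C)C | intermediate
21 | (2R,5E)-1-[(tert-butyldimethylsilyl)oxy]-2-methylhept-5-en-4-ol, both C4 epimers | C/C=C/C(O)C[C@@H](C)CO[Si](C)(C)C(C)(C)C | intermediate
22 | (2R,5E)-1-[(tert-butyldimethylsilyl)oxy]-2-methylhept-5-en-4-one | C/C=C/C(=O)C[C@@H](C)CO[Si](C)(C)C(C)(C)C | intermediate
23 | (2R,4R,5E)-1-[(tert-butyldimethylsilyl)oxy]-2-methylhept-5-en-4-ol | C/C=C/[C@H](O)C[C@@H](C)CO[Si](C)(C)C(C)(C)C | intermediate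
24 | (2R,4R,5E)-1-[(tert-butyldimethylsilyl)oxy]-2-methylhept-5-en-4-yl 2-{4-[(2S)-1-(benzenesulfonyl)propan-2-yl]-5-(benzyloxy)pyridin-3-yl}acetate | C/C=C/[C@@H](C[C@@H](C)CO[Si](C)(C)C(C)(C)C)OC(=O)Cc1cncc(OCc2ccccc2)c1[C@H](C)CS(=O)(=O)c1ccccc1 | intermediate
25 | (Z)-trimethylsilyl ketene acetal of ester 24, aryl cis to OSiMe3 (formed in the flask) | C/C=C/[C@@H](C[C@@H](C)CO[Si](C)(C)C(C)(C)C)O/C(O[Si](C)(C)C)=C/c1cncc(OCc2ccccc2)c1[C@H](C)CS(=O)(=O)c1ccccc1 | intermediate
26 | trimethylsilyl ester of acid 27 (formed in the flask) | C[C@H](C/C=C/[C@H](C)[C@@H](c1cncc(OCc2ccccc2)c1[C@H](C)CS(=O)(=O)c1ccccc1)C(=O)O[Si](C)(C)C)CO[Si](C)(C)C(C)(C)C | intermediate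
27 | (2S,3S,4E,7R)-2-{4-[(2S)-1-(benzenesulfonyl)propan-2-yl]-5-(benzyloxy)pyridin-3-yl}-8-[(tert-butyldimethylsilyl)oxy]-3,7-dimethyloct-4-enoic acid | C[C@H](C/C=C/[C@H](C)[C@@H](c1cncc(OCc2ccccc2)c1[C@H](C)CS(=O)(=O)c1ccccc1)C(=O)O)CO[Si](C)(C)C(C)(C)C | intermediate
28 | (2S,3S,4E,7R)-2-{4-[(2S)-1-(benzenesulfonyl)propan-2-yl]-5-(benzyloxy)pyridin-3-yl}-8-[(tert-butyldimethylsilyl)oxy]-3,7-dimethyloct-4-en-1-ol | C[C@H](C/C=C/[C@H](C)[C@@H](c1cncc(OCc2ccccc2)c1[C@H](C)CS(=O)(=O)c1ccccc1)CO)CO[Si](C)(C)C(C)(C)C | intermediate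
29 | 4-[(2S)-1-(benzenesulfonyl)propan-2-yl]-3-(benzyloxy)-5-[(2S,3S,4E,7R)-8-[(tert-butyldimethylsilyl)oxy]-1-iodo-3,7-dimethyloct-4-en-2-yl]pyridine | C[C@H](C/C=C/[C@H](C)[C@@H](c1cncc(OCc2ccccc2)c1[C@H](C)CS(=O)(=O)c1ccccc1)CI)CO[Si](C)(C)C(C)(C)C | intermediate
30 | potassium α-sulfonyl carbanion of iodide 29 (formed in the flask) | [K+].C[C@H](C/C=C/[C@H](C)[C@@H](c1cncc(OCc2ccccc2)c1[C@H](C)[CH-]S(=O)(=O)c1ccccc1)CI)CO[Si](C)(C)C(C)(C)C | intermediate
31 | (5S,8S)-6-(benzenesulfonyl)-4-(benzyloxy)-8-[(2S,3E,6R)-7-[(tert-butyldimethylsilyl)oxy]-6-methylhept-3-en-2-yl]-5-methyl-5,6,7,8-tetrahydroisoquinoline, both C6 epimers | C[C@H](C/C=C/[C@H](C)[C@@H]1CC([C@@H](C)c2c(OCc3ccccc3)cncc21)S(=O)(=O)c1ccccc1)CO[Si](C)(C)C(C)(C)C | intermediate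
32 | (5R,8S)-4-(benzyloxy)-8-[(2S,3E,6R)-7-[(tert-butyldimethylsilyl)oxy]-6-methylhept-3-en-2-yl]-5-methyl-5,6,7,8-tetrahydroisoquinoline | C[C@H](C/C=C/[C@H](C)[C@@H]1CC[C@@H](C)c2c(OCc3ccccc3)cncc21)CO[Si](C)(C)C(C)(C)C | intermediate
33 | (5R,8S)-4-(benzyloxy)-8-[(2S,6R)-7-[(tert-butyldimethylsilyl)oxy]-6-methylheptan-2-yl]-5-methyl-5,6,7,8-tetrahydroisoquinoline | C[C@H](CCC[C@H](C)[C@@H]1CC[C@@H](C)c2c(OCc3ccccc3)cncc21)CO[Si](C)(C)C(C)(C)C | intermediate
34 | tert-butyl acetate | CC(=O)OC(C)(C)C | starting material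
35 | lithium enolate of tert-butyl acetate (formed in the flask) | [Li]OC(=C)OC(C)(C)C | intermediate
36 | N-(trifluoromethanesulfonyl)isoquinolinium triflate of 33 (formed in the flask) | C[C@H](CCC[C@H](C)[C@@H]1CC[C@@H](C)c2c(OCc3ccccc3)c[n+](S(=O)(=O)C(F)(F)F)cc21)CO[Si](C)(C)C(C)(C)C.[O-]S(=O)(=O)C(F)(F)F | intermediate
37 | ring-opened N-triflyl azatriene: ring B as a cyclohexene carrying CH=N–SO2CF3 on the former C8a and C(OBn)=CH–NBn2 on the former C4a; drawn for amine attack at the CH next to the benzyloxy carbon, exocyclic double-bond geometry left open (formed in the flask) | C[C@H](CCC[C@H](C)[C@@H]1CC[C@@H](C)C(C(OCc2ccccc2)=CN(Cc2ccccc2)Cc2ccccc2)=C1C=NS(=O)(=O)C(F)(F)F)CO[Si](C)(C)C(C)(C)C | intermediate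
38 | lithium salt of the adduct of 35 to the C=N bond of 37 (β-triflamido tert-butyl ester; new centre not defined; formed in the flask) | C[C@H](CCC[C@H](C)[C@@H]1CC[C@@H](C)C(C(OCc2ccccc2)=CN(Cc2ccccc2)Cc2ccccc2)=C1C(CC(=O)OC(C)(C)C)[N-]S(=O)(=O)C(F)(F)F)CO[Si](C)(C)C(C)(C)C.[Li+] | intermediate
39 | tert-butyl amino-trienoate: as 37 with CH=CH–CO2tBu in place of CH=N–SO2CF3 (formed in the flask) | C[C@H](CCC[C@H](C)[C@@H]1CC[C@@H](C)C(C(OCc2ccccc2)=CN(Cc2ccccc2)Cc2ccccc2)=C1C=CC(=O)OC(C)(C)C)CO[Si](C)(C)C(C)(C)C | intermediate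
40 | 6-(dibenzylamino)cyclohexa-1,3-diene from electrocyclisation of 39: ring A with sp3 C6 (NBn2) and C7 (CO2tBu), configuration there not defined (formed in the flask) | C[C@H](CCC[C@H](C)[C@@H]1CC[C@@H](C)C2=C(OCc3ccccc3)C(N(Cc3ccccc3)Cc3ccccc3)C(C(=O)OC(C)(C)C)C=C21)CO[Si](C)(C)C(C)(C)C | intermediate
41 | tert-butyl (5R,8S)-4-(benzyloxy)-8-[(2S,6R)-7-[(tert-butyldimethylsilyl)oxy]-6-methylheptan-2-yl]-5-methyl-5,6,7,8-tetrahydronaphthalene-2-carboxylate | C[C@H](CCC[C@H](C)[C@@H]1CC[C@@H](C)c2c(OCc3ccccc3)cc(C(=O)OC(C)(C)C)cc21)CO[Si](C)(C)C(C)(C)C | intermediate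
42 | tert-butyl (5R,8S)-4-(benzyloxy)-8-[(2S,6R)-7-hydroxy-6-methylheptan-2-yl]-5-methyl-5,6,7,8-tetrahydronaphthalene-2-carboxylate | C[C@H](CCC[C@H](C)[C@@H]1CC[C@@H](C)c2c(OCc3ccccc3)cc(C(=O)OC(C)(C)C)cc21)CO | intermediate
43 | 3-phenylpropanoyl chloride | O=C(Cl)CCc1ccccc1 | starting material
44 | tert-butyl (5R,8S)-4-(benzyloxy)-5-methyl-8-[(2S,6R)-6-methyl-7-[(3-phenylpropanoyl)oxy]heptan-2-yl]-5,6,7,8-tetrahydronaphthalene-2-carboxylate | C[C@H](CCC[C@H](C)[C@@H]1CC[C@@H](C)c2c(OCc3ccccc3)cc(C(=O)OC(C)(C)C)cc21)COC(=O)CCc1ccccc1 | intermediate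
45 | (5R,8S)-4-(benzyloxy)-5-methyl-8-[(2S,6R)-6-methyl-7-[(3-phenylpropanoyl)oxy]heptan-2-yl]-5,6,7,8-tetrahydronaphthalene-2-carboxylic acid | C[C@H](CCC[C@H](C)[C@@H]1CC[C@@H](C)c2c(OCc3ccccc3)cc(C(=O)O)cc21)COC(=O)CCc1ccccc1 | intermediate
46 | (5R,8S)-4-hydroxy-5-methyl-8-[(2S,6R)-6-methyl-7-[(3-phenylpropanoyl)oxy]heptan-2-yl]-5,6,7,8-tetrahydronaphthalene-2-carboxylic acid (CNP0511546.1) | C[C@H](CCC[C@H](C)[C@@H]1CC[C@@H](C)c2c(O)cc(C(=O)O)cc21)COC(=O)CCc1ccccc1 | target

**Step count**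
Total steps: 25. Longest linear sequence: 21 steps (steps 1–9 and 14–25, from 1); steps 10–13 make the side-chain fragment 23.

**Steps most likely to fail**

1. Step 21 (proposed new method). The ester enolate may act as a base toward azatriene 37 instead of adding to its C=N terminus, or the lateral C4–H of the N-triflylpyridinium may ionise before the amine adds, so that no trienoate forms or C4 is scrambled. Fallback, stepwise and by known reaction types, setting out from 33 and coming back at 39: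
   - Zincke reaction of 33 with 1-chloro-2,4-dinitrobenzene (acetone, reflux) should give the N-(2,4-dinitrophenyl)isoquinolinium chloride F1.
   - Ring opening with dibenzylamine and alkaline hydrolysis of the resulting pentamethinium salt should give the 5-(dibenzylamino)dienal (Zincke aldehyde) F2, drawn as the isomer with the formyl group on the former C8a; the other isomer leads to the same arene.
   - Horner–Wadsworth–Emmons olefination of F2 with tert-butyl (diethoxyphosphoryl)acetate and NaH in THF gives amino-trienoate 39, which is heated to 41 through 40 as in step 21.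

2. Step 8. Transfer of the zinc enolate to the arylpalladium bromide may be too slow next to the branched ortho substituent, so that the C–Br bond is simply reduced. Fallback from 13, coming back at 16 and bypassing 15:
   - Suzuki–Miyaura allylation (allylboronic acid pinacol ester, Pd(dppf)Cl2, CsF, THF, reflux) to 4-[(2S)-1-(benzenesulfonyl)propan-2-yl]-3-(benzyloxy)-5-(prop-2-en-1-yl)pyridine F3.
   - Ozonolysis of the pyridinium salt (O3, CF3CO2H 1 equiv, CH2Cl2/MeOH, −78 °C; Me2S) to the arylacetaldehyde F4.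
   - Pinnick oxidation (NaClO2, NaH2PO4, 2-methylbut-2-ene) to acid 16.

3. Step 13. The oxazaborolidine may discriminate poorly between the propenyl group and the β-branched alkyl chain, and any C4-epimer of 23 would be carried by the Claisen rearrangement into the wrong C1/C11 pair. Fallback from 21, coming back at 23 and bypassing 22: Sharpless kinetic resolution of the epimer mixture (Ti(OiPr)4, L-(+)-diisopropyl tartrate, tBuOOH, 4 Å molecular sieves, CH2Cl2, −20 °C). The (4S)-epimer should be epoxidised to the erythro epoxy alcohol (1S,3R)-4-[(tert-butyldimethylsilyl)oxy]-3-methyl-1-[(2S,3S)-3-methyloxiran-2-yl]butan-1-ol F5, and the slow-reacting (4R)-alcohol 23 is recovered.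

Further compounds
F1 | step 21 | (5R,8S)-4-(benzyloxy)-8-[(2S,6R)-7-[(tert-butyldimethylsilyl)oxy]-6-methylheptan-2-yl]-2-(2,4-dinitrophenyl)-5-methyl-5,6,7,8-tetrahydroisoquinolin-2-ium chloride | C[C@H](CCC[C@H](C)[C@@H]1CC[C@@H](C)c2c(OCc3ccccc3)c[n+](-c3ccc(cc3[N+](=O)[O-])[N+](=O)[O-])cc21)CO[Si](C)(C)C(C)(C)C.[Cl-]
F2 | step 21 | Zincke aldehyde: ring B as a cyclohexene carrying CHO on the former C8a and C(OBn)=CH–NBn2 on the former C4a, configuration at C1, C4, C11 and C15 as in 33 | C[C@H](CCC[C@H](C)[C@@H]1CC[C@@H](C)C(C(OCc2ccccc2)=CN(Cc2ccccc2)Cc2ccccc2)=C1C=O)CO[Si](C)(C)C(C)(C)C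
F3 | step 8 | 4-[(2S)-1-(benzenesulfonyl)propan-2-yl]-3-(benzyloxy)-5-(prop-2-en-1-yl)pyridine | C=CCc1cncc(OCc2ccccc2)c1[C@H](C)CS(=O)(=O)c1ccccc1
F4 | step 8 | 2-{4-[(2S)-1-(benzenesulfonyl)propan-2-yl]-5-(benzyloxy)pyridin-3-yl}acetaldehyde | O=CCc1cncc(OCc2ccccc2)c1[C@H](C)CS(=O)(=O)c1ccccc1
F5 | step 13 | (1S,3R)-4-[(tert-butyldimethylsilyl)oxy]-3-methyl-1-[(2S,3S)-3-methyloxiran-2-yl]butan-1-ol | C[C@@H]1O[C@H]1[C@@H](O)C[C@@H](C)CO[Si](C)(C)C(C)(C)C
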